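The benzene ring is not functionalised but assembled: ring atoms C2(Br), C3(Br), C4 (carbon substituent) and C5(H) of the target are the C3–C4–C5–C6 edge of methyl 3,4-dibromo-2-oxo-2H-pyran-5-carboxylate, while C1(O) and C6 come from 1,1-dimethoxyethene. One inverse-demand (4+2) cycloaddition, with loss of CO2 and methanol, forms the C1–C2 and C5–C6 bonds and delivers the arene with the vicinal dibromide, the oxygen and the carboxyl carbon already in their final positions. The pyrone is built in three steps from dimethyl 3-oxopentanedioate; demethylation, one ortho-bromination and ester reduction finish the synthesis.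

Key step: step 4

Remark: the target is achiral; 3 and 4 are alkene-isomer (tautomer) mixtures and 9 is a racemate, which is of no consequence because all three react on in the flask.

Step 1
Reactants: 1 dimethyl 3-oxopentanedioate; 2 trimethyl orthoformate
Product: 5 methyl 4-hydroxy-2-oxo-2H-pyran-5-carboxylate, via methoxymethylidene diester 3 (not isolated), via hydroxymethylidene diester 4 (not isolated)
Conditions: Ac2O (2.2 equiv), 120 °C; concentrate; then 2 M aq. HCl, 50 °C
Reagents that add atoms: water, O
Why: Orthoformate alkoxymethylenation of one active methylene (Ac2O traps the methanol) should give 3, aqueous acid hydrolyses this vinylogous carbonate to 4, and the enol OH of 4 lactonises onto the distal ester in a six-membered acyl substitution that ends in the stable 4-hydroxy-2-pyrone, a condensation–cyclisation sequence known for acetonedicarboxylate esters.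

Step 2
Reactants: 5 methyl 4-hydroxy-2-oxo-2H-pyran-5-carboxylate
Product: 6 methyl 3-bromo-4-hydroxy-2-oxo-2H-pyran-5-carboxylate
Conditions: NBS (1.05 equiv), MeCN, 0 °C → rt
Reagents that add atoms: N-bromosuccinimide, O=C1CCC(=O)N1Br
Why: Electrophilic bromination at the enolic C3, the only nucleophilic C–H of the 4-hydroxy-2-pyrone (C6–H sits on an electrophilic carbon), as is routine for 4-hydroxy-2-pyrones and 4-hydroxycoumarins.

Step 3
Reactants: 6 methyl 3-bromo-4-hydroxy-2-oxo-2H-pyran-5-carboxylate
Product: 7 methyl 3,4-dibromo-2-oxo-2H-pyran-5-carboxylate
Conditions: POBr3 (1.5 equiv), DMF (cat.), MeCN, 70 °C; ice-water quench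
Reagents that add atoms: phosphoryl bromide, O=P(Br)(Br)Br
Why: Deoxybromination of a vinylogous acid, in which O-phosphorylation (Vilsmeier-type activation) makes the 4-oxygen a leaving group and bromide replaces it by addition–elimination at C4, the standard way from 4-hydroxy-2-pyrones to 4-bromo-2-pyrones, with the ester and the C3 bromide as spectators.

Step 4
Reactants: 7 methyl 3,4-dibromo-2-oxo-2H-pyran-5-carboxylate; 8 1,1-dimethoxyethene
Product: 11 methyl 2,3-dibromo-4-methoxybenzoate, via bicyclic lactone 9 (not isolated), via cyclohexadiene ketal 10 (not isolated)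
Conditions: 8 (3 equiv), toluene, rt → 110 °C, sealed tube
Reagents that add atoms: none
Why: The pyrone, whose LUMO is lowered by the lactone, the 5-ester and two bromines, serves as the 4π partner: the CH2 terminus of 8 bonds to pyrone C6 and the acetal carbon to C3 in an asynchronous, possibly zwitterionic, inverse-demand (4+2) addition that gives the 2-oxabicyclo[2.2.2]oct-5-en-3-one 9. Retro-(4+2) extrusion of CO2 then gives cyclohexadiene ketal 10, and 1,2-elimination of methanol aromatises it to 11; the closest known reaction type is the conversion of coumalate esters and 3-bromo-2-pyrones into alkoxybenzoates with ketene acetals. The carbocycle closes by an intermolecular two-bond (4+2) annulation of four pyrone carbons with the two carbons of 8, so no endo or exo cyclisation mode applies. The two bridgehead stereocentres of 9 form as a racemate, are tied to each other by the bicycle and vanish on aromatisation, so nothing has to be controlled. The step needs regioselectivity and chemoselectivity over displacement of the C4 bromide: attack at C6 gives an anion delocalised into both the 5-ester and the lactone carbonyl, whereas attack at C4 would be stabilised by the lactone alone, so the methoxy-bearing carbon should end up next to the former C3 with both C–Br bonds intact.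

Step 5
Reactants: 11 methyl 2,3-dibromo-4-methoxybenzoate
Product: 12 methyl 2,3-dibromo-4-hydroxybenzoate
Conditions: BBr3 (1.5 equiv), CH2Cl2, −78 → 0 °C; H2O
Reagents that add atoms: none
Why: Lewis acid-mediated ether cleavage, in which BBr3 complexes the aryl ether oxygen and bromide removes the methyl group by SN2 attack, a process that at or below 0 °C is faster than cleavage of the methyl ester and leaves aryl bromides untouched.

Step 6
Reactants: 12 methyl 2,3-dibromo-4-hydroxybenzoate
Product: 13 methyl 2,3,5-tribromo-4-hydroxybenzoate
Conditions: Br2 (1.05 equiv), AcOH, rt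
Reagents that add atoms: bromine, BrBr
Why: Electrophilic aromatic bromination directed by the phenol OH to its only free ortho position (C5 of the benzoate), since the other ortho position carries bromine and the para position the ester, so a single regioisomer is expected.

Step 7
Reactants: 13 methyl 2,3,5-tribromo-4-hydroxybenzoate
Product: 14 2,3,6-tribromo-4-(hydroxymethyl)phenol
Conditions: i-Bu2AlH (4 equiv), CH2Cl2, −78 → 0 °C; aq. KNaC4H4O6, then 1 M HCl to pH 4
Reagents that add atoms: none
Why: Hydride reduction of the ester to the primary alcohol through the aldehyde, with one equivalent of i-Bu2AlH consumed by the phenol, aryl bromides being inert to this hydride at these temperatures and the mild tartrate work-up sparing the p-hydroxybenzylic alcohol.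

Compound list
1 | dimethyl 3-oxopentanedioate | COC(=O)CC(=O)CC(=O)OC | starting material
2 | trimethyl orthoformate | COC(OC)OC | starting material
3 | dimethyl 2-(methoxymethylidene)-3-oxopentanedioate (E/Z mixture, forms in the flask) | COC=C(C(=O)OC)C(=O)CC(=O)OC | intermediate
4 | dimethyl 2-(hydroxymethylidene)-3-oxopentanedioate (enol form, forms in the flask) | OC=C(C(=O)OC)C(=O)CC(=O)OC | intermediate
5 | methyl 4-hydroxy-2-oxo-2H-pyran-5-carboxylate | COC(=O)C1=COC(=O)C=C1O | intermediate
6 | methyl 3-bromo-4-hydroxy-2-oxo-2H-pyran-5-carboxylate | COC(=O)C1=COC(=O)C(Br)=C1O | intermediate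
7 | methyl 3,4-dibromo-2-oxo-2H-pyran-5-carboxylate | COC(=O)C1=COC(=O)C(Br)=C1Br | intermediate
8 | 1,1-dimethoxyethene | C=C(OC)OC | starting material
9 | methyl 4,5-dibromo-8,8-dimethoxy-3-oxo-2-oxabicyclo[2.2.2]oct-5-ene-6-carboxylate (racemate, one enantiomer drawn; bridgeheads tied by the bicycle; forms in the flask) | COC(=O)C1=C(Br)[C@@]2(Br)C(=O)O[C@@H]1CC2(OC)OC | intermediate
10 | methyl 5,6-dibromo-4,4-dimethoxycyclohexa-1,5-diene-1-carboxylate (forms in the flask) | COC(=O)C1=CCC(OC)(OC)C(Br)=C1Br | intermediate
11 | methyl 2,3-dibromo-4-methoxybenzoate | COC(=O)c1ccc(OC)c(Br)c1Br | intermediate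
12 | methyl 2,3-dibromo-4-hydroxybenzoate | COC(=O)c1ccc(O)c(Br)c1Br | intermediate
13 | methyl 2,3,5-tribromo-4-hydroxybenzoate | COC(=O)c1cc(Br)c(O)c(Br)c1Br | intermediate
14 | 2,3,6-tribromo-4-(hydroxymethyl)phenol | OCc1cc(Br)c(O)c(Br)c1Br | target

Total step count: 7 steps.
Longest linear sequence: 7 steps (1 → 14); ketene acetal 8 enters at step 4.

Steps most likely to fail

Step 4 (key step). The ketene acetal may add at C4 and expel bromide, or the first adduct at C6 may open the lactone instead of closing onto the bromine-bearing C3. The fallback removes the C4 bromine from the cycloaddition and installs it afterwards by directed metalation. It sets out from ketene acetal 8, which is heated in toluene with commercial methyl 3-bromo-2-oxo-2H-pyran-5-carboxylate F1, a pyrone with no leaving group at C4. The same sequence, well precedented for this bromocoumalate class, should pass through methyl 4-bromo-8,8-dimethoxy-3-oxo-2-oxabicyclo[2.2.2]oct-5-ene-6-carboxylate F2 and methyl 5-bromo-4,4-dimethoxycyclohexa-1,5-diene-1-carboxylate F3 to methyl 3-bromo-4-methoxybenzoate F4. Treatment of F4 with (2,2,6,6-tetramethylpiperidin-1-yl)MgCl·LiCl in THF at −20 °C should magnesiate C2–H, the position flanked by the ester and the bromine, to give chloro[2-bromo-3-methoxy-6-(methoxycarbonyl)phenyl]magnesium F5. Quenching F5 with BrCl2C–CCl2Br would give 11, where the route is rejoined.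

Step 3. The hydrogen-bonded, electron-poor 4-hydroxyl may resist activation, or the lactone may be opened or degraded by hot phosphoryl bromide and the acid it releases. The fallback separates activation from halide delivery. It sets out from 6, which with Tf2O and pyridine in CH2Cl2 at −78 → 0 °C should give methyl 3-bromo-2-oxo-4-{[(trifluoromethyl)sulfonyl]oxy}-2H-pyran-5-carboxylate F6. LiBr in acetone at rt then replaces the vinylogous acyl triflate by addition–elimination and returns to the route at 7.

Step 5. BBr3 may also cleave the methyl ester, giving incomplete or unselective dealkylation. The fallback gives up selectivity on purpose. It sets out from 11, which with excess BBr3 in CH2Cl2 at rt followed by water should lose both methyl groups to give 2,3-dibromo-4-hydroxybenzoic acid F7. Fischer esterification of F7 (MeOH, cat. H2SO4, reflux) esterifies the acid but not the phenol and returns to the route at 12.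

Further compounds
F1 | step 4 | methyl 3-bromo-2-oxo-2H-pyran-5-carboxylate | COC(=O)C1=COC(=O)C(Br)=C1
F2 | step 4 | methyl 4-bromo-8,8-dimethoxy-3-oxo-2-oxabicyclo[2.2.2]oct-5-ene-6-carboxylate (racemate, one enantiomer drawn) | COC(=O)C1=C[C@@]2(Br)C(=O)O[C@@H]1CC2(OC)OC
F3 | step 4 | methyl 5-bromo-4,4-dimethoxycyclohexa-1,5-diene-1-carboxylate | COC(=O)C1=CCC(OC)(OC)C(Br)=C1
F4 | step 4 | methyl 3-bromo-4-methoxybenzoate | COC(=O)c1ccc(OC)c(Br)c1
F5 | step 4 | chloro[2-bromo-3-methoxy-6-(methoxycarbonyl)phenyl]magnesium | COC(=O)c1ccc(OC)c(Br)c1[Mg]Cl
F6 | step 3 | methyl 3-bromo-2-oxo-4-{[(trifluoromethyl)sulfonyl]oxy}-2H-pyran-5-carboxylate | COC(=O)C1=COC(=O)C(Br)=C1OS(=O)(=O)C(F)(F)F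
F7 | step 5 | 2,3-dibromo-4-hydroxybenzoic acid | OC(=O)c1ccc(O)c(Br)c1Br
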